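**Retrosynthetic overview**
- Target 11 ⇒ O-acylation of the single possible enolate of 1,2-diketone 8 with isovaleryl chloride 9 (C2'–O ester bond; side chain numbered C1' = ring-bound carbonyl, C2', C3').
- Diketone 8 ⇒ α-methylene oxidation of aryl isobutyl ketone 7 ⇐ secondary alcohol 6 ⇐ homoallylic alcohol 5 (alkene hydrogenation).
- Key C1'–C2' disconnection: Barbier carbonyl allylation of 8-formyl-7-methoxycoumarin 3 with methallyl bromide 4, which brings in the whole C4 branch.
- Aldehyde 3 ⇒ O-methylation and C8 formylation of umbelliferone 1.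
- Rings: the coumarin bicycle is bought intact in 1; no ring is formed in the route.

Assumption: the target has no stereocentre and its alkene carries two identical methyl groups, so it is achiral and needs no stereocontrol; the carbinol centre of 5 and 6 is carried racemic and is removed in step 5.

**Step 1**
Reactants: 1 umbelliferone (7-hydroxy-2H-chromen-2-one)
Product: 2 7-hydroxy-2-oxo-2H-chromene-8-carbaldehyde
Conditions: HMTA (3 equiv), TFA, reflux, 12 h; then H2O, 60 °C, 1 h
Reagents that add atoms: hexamethylenetetramine (C1N2CN3CN1CN(C2)C3); water (O)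
Why: Duff ortho-formylation of the phenol, which in 7-hydroxycoumarins goes to C8 rather than C6 because the C7–C8 bond has the higher double-bond character.

**Step 2**
Reactants: 2 7-hydroxy-2-oxo-2H-chromene-8-carbaldehyde
Product: 3 7-methoxy-2-oxo-2H-chromene-8-carbaldehyde
Conditions: MeI, K2CO3, DMF, rt, 12 h
Reagents that add atoms: iodomethane (CI)
Why: Williamson O-methylation of the acidic, chelated phenol; the aldehyde and lactone are inert to carbonate in DMF.

**Step 3**
Reactants: 3 7-methoxy-2-oxo-2H-chromene-8-carbaldehyde; 4 methallyl bromide (3-bromo-2-methylprop-1-ene)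
Product: 5 8-(1-hydroxy-3-methylbut-3-en-1-yl)-7-methoxy-2H-chromen-2-one (racemic)
Conditions: Zn dust, THF/sat. aq NH4Cl (1:1), 0 °C → rt
Reagents that add atoms: none
Why: Zinc Barbier carbonyl allylation adds the methallyl unit only to the aldehyde (lactone and pyrone alkene survive aqueous NH4Cl) and forms the C1'–C2' bond; the new carbinol centre is racemic, which is immaterial because step 5 oxidises it.

**Step 4**
Reactants: 5 8-(1-hydroxy-3-methylbut-3-en-1-yl)-7-methoxy-2H-chromen-2-one
Product: 6 8-(1-hydroxy-3-methylbutyl)-7-methoxy-2H-chromen-2-one (racemic)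
Conditions: H2 (1 atm), RhCl(PPh3)3 (5 mol %), PhMe/EtOH (1:1), rt
Reagents that add atoms: none
Why: Homogeneous hydrogenation with Wilkinson's catalyst reduces the unhindered 1,1-disubstituted alkene faster than the conjugated pyrone C3=C4 bond and does not hydrogenolyse the benzylic C–O bond.

**Step 5**
Reactants: 6 8-(1-hydroxy-3-methylbutyl)-7-methoxy-2H-chromen-2-one
Product: 7 7-methoxy-8-(3-methylbutanoyl)-2H-chromen-2-one
Conditions: DMP (1.3 equiv), CH2Cl2, rt
Reagents that add atoms: none
Why: Dess–Martin oxidation of the secondary benzylic alcohol to the aryl ketone under neutral conditions that leave the coumarin untouched.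

**Step 6**
Reactants: 7 7-methoxy-8-(3-methylbutanoyl)-2H-chromen-2-one
Product: 8 7-methoxy-8-(3-methyl-2-oxobutanoyl)-2H-chromen-2-one
Conditions: SeO2 (1.5 equiv), 1,4-dioxane/H2O (20:1), 100 °C
Reagents that add atoms: selenium dioxide (O=[Se]=O)
Why: Riley oxidation converts the only enolisable α-CH2 of the aryl ketone into a carbonyl to give the 1,2-diketone; the coumarin has no allylic C–H for SeO2 to attack.

**Step 7**
Reactants: 8 7-methoxy-8-(3-methyl-2-oxobutanoyl)-2H-chromen-2-one; 9 isovaleryl chloride (3-methylbutanoyl chloride)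
Product: 11 Exotimarin H, via potassium enolate 10 (not isolated)
Conditions: KHMDS (1.05 equiv), THF, −78 °C, 30 min; then 9 (1.2 equiv), −78 → 0 °C
Reagents that add atoms: potassium bis(trimethylsilyl)amide (C[Si](C)(C)[N-][Si](C)(C)C.[K+]; its K+ stays in 10 only)
Why: The diketone has one enolisable C–H, so deprotonation gives a single enolate whose tetrasubstituted carbon is too hindered for C-acylation, and O-acylation by the acid chloride gives the enol ester regiospecifically with no E/Z issue.

**Compound list**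
1 | umbelliferone (7-hydroxy-2H-chromen-2-one) | Oc1ccc2ccc(=O)oc2c1 | starting material
2 | 7-hydroxy-2-oxo-2H-chromene-8-carbaldehyde | Oc1ccc2ccc(=O)oc2c1C=O | intermediate
3 | 7-methoxy-2-oxo-2H-chromene-8-carbaldehyde | COc1ccc2ccc(=O)oc2c1C=O | intermediate
4 | methallyl bromide (3-bromo-2-methylprop-1-ene) | CC(=C)CBr | starting material
5 | 8-(1-hydroxy-3-methylbut-3-en-1-yl)-7-methoxy-2H-chromen-2-one (racemic) | COc1ccc2ccc(=O)oc2c1C(O)CC(C)=C | intermediate
6 | 8-(1-hydroxy-3-methylbutyl)-7-methoxy-2H-chromen-2-one (racemic) | COc1ccc2ccc(=O)oc2c1C(O)CC(C)C | intermediate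
7 | 7-methoxy-8-(3-methylbutanoyl)-2H-chromen-2-one | COc1ccc2ccc(=O)oc2c1C(=O)CC(C)C | intermediate
8 | 7-methoxy-8-(3-methyl-2-oxobutanoyl)-2H-chromen-2-one | COc1ccc2ccc(=O)oc2c1C(=O)C(=O)C(C)C | intermediate
9 | isovaleryl chloride (3-methylbutanoyl chloride) | CC(C)CC(=O)Cl | starting material
10 | potassium enolate of 8 (potassium 1-(7-methoxy-2-oxo-2H-chromen-8-yl)-3-methyl-1-oxobut-2-en-2-olate) | COc1ccc2ccc(=O)oc2c1C(=O)C([O-])=C(C)C.[K+] | intermediate
11 | Exotimarin H | COc1ccc2ccc(=O)oc2c1C(=O)C(OC(=O)CC(C)C)=C(C)C | target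

**Totals**
Total step count: 7. Longest linear sequence: 7 steps (1 → 11).

**Three steps most likely to fail**

Step 4 (the pyrone C3=C4 bond may be reduced as well). The fallback sets out from 5 and comes back at 7, so it also replaces step 5. Oxidise 5 with DMP (CH2Cl2, rt) to the β,γ-unsaturated ketone 7-methoxy-8-(3-methylbut-3-enoyl)-2H-chromen-2-one F1. Move the alkene into conjugation with catalytic DBU (CH2Cl2, rt) to give the enone 7-methoxy-8-(3-methylbut-2-enoyl)-2H-chromen-2-one F2. Then deliver hydride 1,4 with Stryker's reagent ([(Ph3P)CuH]6, wet benzene/THF, rt); the ketone-conjugated alkene is far more electrophilic than the pyrone, and protonation of the copper enolate gives 7.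

Step 6 (SeO2 may be sluggish on the hindered ketone or over-oxidise the isopropyl C–H). The fallback sets out from 7 and comes back at 8. Soft enolisation with TMSOTf/Et3N (CH2Cl2, 0 °C) gives the silyl enol ether (Z)-7-methoxy-8-[3-methyl-1-(trimethylsilyloxy)but-1-en-1-yl]-2H-chromen-2-one F3. Rubottom oxidation with mCPBA (NaHCO3, CH2Cl2, 0 °C) gives the α-silyloxy ketone 7-methoxy-8-[3-methyl-2-(trimethylsilyloxy)butanoyl]-2H-chromen-2-one F4; the electron-poor pyrone alkene is inert to the peracid. 1 M HCl/THF cleaves it to the α-hydroxy ketone 8-(2-hydroxy-3-methylbutanoyl)-7-methoxy-2H-chromen-2-one F5, and DMP (CH2Cl2, rt) oxidises that to 8.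

Step 7 (the potassium enolate may decompose or acylate poorly). The fallback sets out from 8 and comes back at 11. Trap the enol under non-basic conditions with TMSOTf/Et3N (CH2Cl2, 0 °C) as the isolable silyl enol ether 7-methoxy-8-[3-methyl-2-(trimethylsilyloxy)but-2-enoyl]-2H-chromen-2-one F6. Then treat F6 with anhydrous CsF and isovaleryl chloride 9 (MeCN, 0 °C → rt); fluoride removes the silyl group and the oxygen is acylated in the same operation to give 11.

**Further compounds**
F1 | step 4 | 7-methoxy-8-(3-methylbut-3-enoyl)-2H-chromen-2-one | COc1ccc2ccc(=O)oc2c1C(=O)CC(C)=C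
F2 | step 4 | 7-methoxy-8-(3-methylbut-2-enoyl)-2H-chromen-2-one | COc1ccc2ccc(=O)oc2c1C(=O)C=C(C)C
F3 | step 6 | (Z)-7-methoxy-8-[3-methyl-1-(trimethylsilyloxy)but-1-en-1-yl]-2H-chromen-2-one | COc1ccc2ccc(=O)oc2c1/C(O[Si](C)(C)C)=C/C(C)C
F4 | step 6 | 7-methoxy-8-[3-methyl-2-(trimethylsilyloxy)butanoyl]-2H-chromen-2-one (racemic) | COc1ccc2ccc(=O)oc2c1C(=O)C(O[Si](C)(C)C)C(C)C
F5 | step 6 | 8-(2-hydroxy-3-methylbutanoyl)-7-methoxy-2H-chromen-2-one (racemic) | COc1ccc2ccc(=O)oc2c1C(=O)C(O)C(C)C
F6 | step 7 | 7-methoxy-8-[3-methyl-2-(trimethylsilyloxy)but-2-enoyl]-2H-chromen-2-one | COc1ccc2ccc(=O)oc2c1C(=O)C(O[Si](C)(C)C)=C(C)C
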